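**Retrosynthetic overview**

1. The route rests on the side-chain aldol unit C5(OH)–C1′H2–C2′(=O) of target 20. It is treated as a 5,5-disubstituted 2-isoxazoline spiro-fused at C5 of the six-membered ring, and C2′ with its heptadeca-8,11-dienyl chain is the C1–C18 linoleyl skeleton.
2. 20 ⇐ spiro-isoxazoline enone 18 by N–O cleavage and imine hydrolysis. 18 ⇐ ketone 15 by dehydrogenation, which can only give C2=C3 because C5 carries no hydrogen. 15 ⇐ carbinol 14 by oxidation.
3. 14 ⇐ [3+2] cycloaddition of linoleonitrile oxide 13 to the exocyclic alkene of (S)-3-methylidenecyclohexan-1-ol 7, directed by its magnesium alkoxide; this forms C1′–C2′ and C5–O.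
4. 13 ⇐ linoleyl alcohol 8 via aldehyde, oxime and hydroximoyl chloride 11. 7 ⇐ cis-cyclohexane-1,3-diol 1 by lipase desymmetrisation, silyl/acetyl exchange, oxidation and methylenation.
5. Ring order: the carbocycle is bought; the isoxazoline is the only ring formed (step 10) and is opened again in step 14.

Key step: step 10

Remark: the C=N geometry of 10 and 11 is left open because both isomers give the same nitrile oxide 13; locants C1–C6 and C1′, C2′ refer to the target, spiro locants (O1, N2, C3–C10) to the isoxazoline intermediates.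

**Route**

Step 1
Reactants: 1 cis-cyclohexane-1,3-diol
Product: 2 (1R,3S)-3-hydroxycyclohexyl acetate
Conditions: Candida antarctica lipase B (immobilised), vinyl acetate, THF, rt
Reagents that add atoms: vinyl acetate, CC(=O)OC=C
Why: Lipase-catalysed irreversible transesterification desymmetrises the meso-diol; following the usual enantiopreference of lipases for secondary alcohols the (R)-carbinol is acylated, so the free hydroxyl should sit on the (S) carbon.

Step 2
Reactants: 2 (1R,3S)-3-hydroxycyclohexyl acetate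
Product: 3 (1R,3S)-3-[(tert-butyldiphenylsilyl)oxy]cyclohexyl acetate
Conditions: TBDPSCl, imidazole, DMF, rt
Reagents that add atoms: tert-butyl(chloro)diphenylsilane, CC(C)(C)[Si](Cl)(c1ccccc1)c1ccccc1
Why: Imidazole-promoted silylation of the remaining secondary alcohol; no stereocentre is touched.

Step 3
Reactants: 3 (1R,3S)-3-[(tert-butyldiphenylsilyl)oxy]cyclohexyl acetate
Product: 4 (1R,3S)-3-[(tert-butyldiphenylsilyl)oxy]cyclohexan-1-ol
Conditions: K2CO3 (cat.), MeOH, 0 °C to rt
Reagents that add atoms: none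
Why: Base-catalysed methanolysis removes the acetate; the bulky silyl ether is stable to carbonate and should not migrate between the cis-1,3 oxygens, which would erode enantiopurity.

Step 4
Reactants: 4 (1R,3S)-3-[(tert-butyldiphenylsilyl)oxy]cyclohexan-1-ol
Product: 5 (3S)-3-[(tert-butyldiphenylsilyl)oxy]cyclohexan-1-one
Conditions: Dess–Martin periodinane, CH2Cl2, rt
Reagents that add atoms: none
Why: Dess–Martin oxidation under near-neutral conditions removes the (R) carbinol without β-elimination of the silyloxy group, leaving the single (S) stereocentre.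

Step 5
Reactants: 5 (3S)-3-[(tert-butyldiphenylsilyl)oxy]cyclohexan-1-one
Product: 6 tert-butyl{[(1S)-3-methylidenecyclohexyl]oxy}diphenylsilane
Conditions: Ph3PCH3Br, KOt-Bu, THF, 0 °C to rt
Reagents that add atoms: methyltriphenylphosphonium bromide, C[P+](c1ccccc1)(c1ccccc1)c1ccccc1.[Br-]
Why: Wittig methylenation; the non-stabilised ylide should add to the cyclohexanone faster than it enolises it, so the β-silyloxy group and the stereocentre are kept.

Step 6
Reactants: 6 tert-butyl{[(1S)-3-methylidenecyclohexyl]oxy}diphenylsilane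
Product: 7 (1S)-3-methylidenecyclohexan-1-ol
Conditions: TBAF, THF, rt
Reagents that add atoms: none
Why: Fluoride-mediated desilylation under non-acidic conditions, so the exocyclic alkene should not move into the ring (the volatile alcohol is concentrated carefully).

Step 7
Reactants: 8 linoleyl alcohol, (9Z,12Z)-octadeca-9,12-dien-1-ol
Product: 9 (9Z,12Z)-octadeca-9,12-dienal
Conditions: Dess–Martin periodinane, CH2Cl2, 0 °C to rt
Reagents that add atoms: none
Why: Dess–Martin oxidation stops at the aldehyde and leaves the skipped (Z,Z)-diene untouched; the aldehyde is used directly.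

Step 8
Reactants: 9 (9Z,12Z)-octadeca-9,12-dienal
Product: 10 (9Z,12Z)-octadeca-9,12-dienal oxime
Conditions: NH2OH·HCl, NaOAc, EtOH/H2O, rt
Reagents that add atoms: hydroxylamine hydrochloride, Cl.NO
Why: Acetate-buffered condensation of an aldehyde with hydroxylamine (oxime formation).

Step 9
Reactants: 10 (9Z,12Z)-octadeca-9,12-dienal oxime
Product: 11 (9Z,12Z)-N-hydroxyoctadeca-9,12-dienimidoyl chloride
Conditions: NCS, DMF, 0 °C to rt, dark
Reagents that add atoms: N-chlorosuccinimide, O=C1CCC(=O)N1Cl
Why: Electrophilic chlorination of the aldoxime carbon (hydroximoyl chloride formation), which should be faster than any reaction of NCS with the unactivated Z-alkenes; the chloride is used crude.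

Step 10
Reactants: 7 (1S)-3-methylidenecyclohexan-1-ol; 11 (9Z,12Z)-N-hydroxyoctadeca-9,12-dienimidoyl chloride
Product: 14 (5S,7S)-3-[(8Z,11Z)-heptadeca-8,11-dien-1-yl]-1-oxa-2-azaspiro[4.5]dec-2-en-7-ol, via bromomagnesium alkoxide 12 (not isolated), via nitrile oxide 13 (not isolated)
Conditions: 7, i-PrOH (3.3 equiv), EtMgBr (3.0 equiv), CH2Cl2, 0 °C; then 11 (1.3 equiv) added slowly, 0 °C to rt
Reagents that add atoms: none
Why: EtMgBr is consumed completely by the two alcohols, giving alkoxide 12 and bromomagnesium isopropoxide; these dehydrochlorinate 11 to nitrile oxide 13, whose oxygen binds the magnesium that carries the substrate alkoxide, and a concerted suprafacial [3+2] cycloaddition joins the dipole carbon to the exocyclic CH2 and the dipole oxygen to the fully substituted ring carbon. The closest known reaction type is the magnesium-alkoxide-directed nitrile oxide cycloaddition of allylic and homoallylic alcohols. The isoxazoline ring closes in this single intermolecular step (bonds C3–C4 and O1–C5), which creates the spiro junction. The new stereocentre C5 is controlled by the C7 carbinol: in the chair with an axial O–Mg bond (little penalty, since the sp2 ring carbon removes one syn-axial hydrogen) the metal can only bridge to a dipole arriving on the axial face, so the ring oxygen should end cis to the hydroxyl, i.e. 5S from the (S) carbinol. The step needs regioselectivity (oxygen to the disubstituted carbon, normal for 1,1-disubstituted alkenes and reinforced because that carbon is nearer the alkoxide), face selectivity (the chelate) and chemoselectivity over the two chain Z-alkenes and over furoxan formation (rate acceleration of the metal-bound alkene, slow addition of 11). Any minor C5 epimer is a diastereomer and is removed by chromatography before the carbinol is oxidised.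

Step 11
Reactants: 14 (5S,7S)-3-[(8Z,11Z)-heptadeca-8,11-dien-1-yl]-1-oxa-2-azaspiro[4.5]dec-2-en-7-ol
Product: 15 (5S)-3-[(8Z,11Z)-heptadeca-8,11-dien-1-yl]-1-oxa-2-azaspiro[4.5]dec-2-en-7-one
Conditions: Dess–Martin periodinane, CH2Cl2, 0 °C to rt
Reagents that add atoms: none
Why: Dess–Martin oxidation of the secondary carbinol removes the C7 stereocentre after it has set C5; the base-free medium avoids retro-oxa-Michael opening of the β-oxygenated ketone, which would racemise C5.

Step 12
Reactants: 15 (5S)-3-[(8Z,11Z)-heptadeca-8,11-dien-1-yl]-1-oxa-2-azaspiro[4.5]dec-2-en-7-one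
Product: 17 (5S)-3-[(8Z,11Z)-heptadeca-8,11-dien-1-yl]-7-[(trimethylsilyl)oxy]-1-oxa-2-azaspiro[4.5]deca-2,7-diene, via lithium enolate 16 (not isolated)
Conditions: LiN(i-Pr)2 (1.1 equiv), THF, −78 °C; then TMSCl, −78 to 0 °C
Reagents that add atoms: chlorotrimethylsilane, C[Si](C)(C)Cl
Why: Kinetic deprotonation by the hindered amide should occur at C8, because C6 is flanked by the quaternary spiro carbon and the side-chain carbonyl is hidden in the isoxazoline; O-silylation traps enolate 16 (regioselective silyl enol ether formation), and the C8 enolate cannot expel the β-oxygen, so C5 is untouched.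

Step 13
Reactants: 17 (5S)-3-[(8Z,11Z)-heptadeca-8,11-dien-1-yl]-7-[(trimethylsilyl)oxy]-1-oxa-2-azaspiro[4.5]deca-2,7-diene
Product: 18 (5S)-3-[(8Z,11Z)-heptadeca-8,11-dien-1-yl]-1-oxa-2-azaspiro[4.5]deca-2,8-dien-7-one
Conditions: Pd(OAc)2 (1.05 equiv), MeCN, rt
Reagents that add atoms: none
Why: Ito–Saegusa oxidation: divalent palladium forms the C8 palladium enolate and β-hydride elimination from C9 gives the enone; the neutral room-temperature conditions should spare the skipped diene and the base-labile C5–O bond.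

Step 14
Reactants: 18 (5S)-3-[(8Z,11Z)-heptadeca-8,11-dien-1-yl]-1-oxa-2-azaspiro[4.5]deca-2,8-dien-7-one
Product: 20 (5S)-5-hydroxy-5-[(10Z,13Z)-2-oxononadeca-10,13-dien-1-yl]cyclohex-2-en-1-one, via hydroxy imine 19 (not isolated)
Conditions: Mo(CO)6, MeCN/H2O, 80 °C
Reagents that add atoms: water, O
Why: Zerovalent molybdenum cleaves the N–O bond reductively and the β-hydroxy imine 19 hydrolyses in the wet medium to the ketone; C=C bonds, the enone included, are not reduced and the C5–O bond is not broken, so the (S) configuration is retained.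

**Compound list**

1 | cis-cyclohexane-1,3-diol (meso) | O[C@@H]1CCC[C@H](O)C1 | starting material
2 | (1R,3S)-3-hydroxycyclohexyl acetate | CC(=O)O[C@@H]1CCC[C@H](O)C1 | intermediate
3 | (1R,3S)-3-[(tert-butyldiphenylsilyl)oxy]cyclohexyl acetate | CC(=O)O[C@@H]1CCC[C@H](O[Si](c2ccccc2)(c2ccccc2)C(C)(C)C)C1 | intermediate
4 | (1R,3S)-3-[(tert-butyldiphenylsilyl)oxy]cyclohexan-1-ol | O[C@@H]1CCC[C@H](O[Si](c2ccccc2)(c2ccccc2)C(C)(C)C)C1 | intermediate
5 | (3S)-3-[(tert-butyldiphenylsilyl)oxy]cyclohexan-1-one | O=C1CCC[C@H](O[Si](c2ccccc2)(c2ccccc2)C(C)(C)C)C1 | intermediate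
6 | tert-butyl{[(1S)-3-methylidenecyclohexyl]oxy}diphenylsilane | C=C1CCC[C@H](O[Si](c2ccccc2)(c2ccccc2)C(C)(C)C)C1 | intermediate
7 | (1S)-3-methylidenecyclohexan-1-ol | C=C1CCC[C@H](O)C1 | intermediate
8 | linoleyl alcohol, (9Z,12Z)-octadeca-9,12-dien-1-ol | CCCCC/C=C\C/C=C\CCCCCCCCO | starting material
9 | (9Z,12Z)-octadeca-9,12-dienal | CCCCC/C=C\C/C=C\CCCCCCCC=O | intermediate
10 | (9Z,12Z)-octadeca-9,12-dienal oxime (C=N isomers) | CCCCC/C=C\C/C=C\CCCCCCCC=NO | intermediate
11 | (9Z,12Z)-N-hydroxyoctadeca-9,12-dienimidoyl chloride | CCCCC/C=C\C/C=C\CCCCCCCC(Cl)=NO | intermediate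
12 | bromomagnesium (1S)-3-methylidenecyclohexan-1-olate | C=C1CCC[C@H](O[Mg]Br)C1 | intermediate
13 | (9Z,12Z)-octadeca-9,12-dienenitrile oxide | CCCCC/C=C\C/C=C\CCCCCCCC#[N+][O-] | intermediate
14 | (5S,7S)-3-[(8Z,11Z)-heptadeca-8,11-dien-1-yl]-1-oxa-2-azaspiro[4.5]dec-2-en-7-ol (ring oxygen cis to hydroxyl) | CCCCC/C=C\C/C=C\CCCCCCCC1=NO[C@]2(C1)CCC[C@H](O)C2 | intermediate
15 | (5S)-3-[(8Z,11Z)-heptadeca-8,11-dien-1-yl]-1-oxa-2-azaspiro[4.5]dec-2-en-7-one | CCCCC/C=C\C/C=C\CCCCCCCC1=NO[C@]2(C1)CCCC(=O)C2 | intermediate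
16 | lithium (5S)-3-[(8Z,11Z)-heptadeca-8,11-dien-1-yl]-1-oxa-2-azaspiro[4.5]deca-2,7-dien-7-olate | CCCCC/C=C\C/C=C\CCCCCCCC1=NO[C@]2(C1)CCC=C(O[Li])C2 | intermediate
17 | (5S)-3-[(8Z,11Z)-heptadeca-8,11-dien-1-yl]-7-[(trimethylsilyl)oxy]-1-oxa-2-azaspiro[4.5]deca-2,7-diene | CCCCC/C=C\C/C=C\CCCCCCCC1=NO[C@]2(C1)CCC=C(O[Si](C)(C)C)C2 | intermediate
18 | (5S)-3-[(8Z,11Z)-heptadeca-8,11-dien-1-yl]-1-oxa-2-azaspiro[4.5]deca-2,8-dien-7-one | CCCCC/C=C\C/C=C\CCCCCCCC1=NO[C@]2(C1)CC=CC(=O)C2 | intermediate
19 | (5S)-5-hydroxy-5-[(10Z,13Z)-2-iminononadeca-10,13-dien-1-yl]cyclohex-2-en-1-one | CCCCC/C=C\C/C=C\CCCCCCCC(=N)C[C@@]1(O)CC=CC(=O)C1 | intermediate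
20 | (5S)-5-hydroxy-5-[(10Z,13Z)-2-oxononadeca-10,13-dien-1-yl]cyclohex-2-en-1-one | CCCCC/C=C\C/C=C\CCCCCCCC(=O)C[C@@]1(O)CC=CC(=O)C1 | target

**Step count**

Total: 14 steps. Longest linear sequence: 11 steps (steps 1–6 and 10–14); steps 7–9 form the second branch.

**Steps most likely to fail**

Step 10. The six-membered magnesium bridge from a homoallylic alkoxide may hold the dipole too loosely, giving poor facial selectivity at C5, and the aliphatic nitrile oxide may be lost to furoxan dimerisation. Fallback: chelation control is given up and the C7 carbinol serves only as a handle for separating diastereomers. The fallback sets out from silyl ether 6 and chloride 11. With base-only generation of the dipole (Et3N, toluene, slow addition, rt) these should give both spiro epimers: (5S,7S)-7-[(tert-butyldiphenylsilyl)oxy]-3-[(8Z,11Z)-heptadeca-8,11-dien-1-yl]-1-oxa-2-azaspiro[4.5]dec-2-ene F1 and its (5R,7S) epimer F2. TBAF in THF then gives 14 and the (5R,7S) alcohol F3, which are separated on silica, and the route is rejoined at 14.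

Step 12. Deprotonation may occur at C6 instead of C8; the C6 enolate can expel the oxime oxygen from C5, which opens the isoxazoline and erases the stereocentre. Fallback: no enolate is made. Ketone 15 is dehydrogenated directly with IBX and 4-methoxypyridine N-oxide in DMSO at rt (single-electron oxidation of the enol); only the C8–C9 bond can be desaturated because C5 has no hydrogen, and palladium is avoided as well. The fallback sets out from 15, comes back at 18, replaces steps 12 and 13 and makes no compound outside the route (F0).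

Step 14. Heating with the metal carbonyl may dehydrate the tertiary β-hydroxy enone towards a 3-substituted phenol, cause retro-aldol cleavage, or move the skipped diene into conjugation. Fallback: the enone is taken out of play during N–O cleavage. From 18, Luche reduction (NaBH4, CeCl3·7H2O, MeOH, −40 °C) should give (5S)-3-[(8Z,11Z)-heptadeca-8,11-dien-1-yl]-1-oxa-2-azaspiro[4.5]deca-2,8-dien-7-ol F4 as C7 epimers, the isoxazoline being inert to borohydride. SmI2 (THF, 0 °C; then B(OH)3, H2O) cleaves the N–O bond, and (10Z,13Z)-1-[(1S)-1,5-dihydroxycyclohex-3-en-1-yl]nonadeca-10,13-dien-2-imine F5 hydrolyses in the flask to (10Z,13Z)-1-[(1R)-1,5-dihydroxycyclohex-3-en-1-yl]nonadeca-10,13-dien-2-one F6. MnO2 (CH2Cl2, rt) oxidises only the allylic carbinol and comes back to the route at 20.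

**Further compounds**

F1 | step 10 | (5S,7S)-7-[(tert-butyldiphenylsilyl)oxy]-3-[(8Z,11Z)-heptadeca-8,11-dien-1-yl]-1-oxa-2-azaspiro[4.5]dec-2-ene | CCCCC/C=C\C/C=C\CCCCCCCC1=NO[C@]2(C1)CCC[C@H](O[Si](c3ccccc3)(c3ccccc3)C(C)(C)C)C2
F2 | step 10 | (5R,7S)-7-[(tert-butyldiphenylsilyl)oxy]-3-[(8Z,11Z)-heptadeca-8,11-dien-1-yl]-1-oxa-2-azaspiro[4.5]dec-2-ene | CCCCC/C=C\C/C=C\CCCCCCCC1=NO[C@@]2(C1)CCC[C@H](O[Si](c3ccccc3)(c3ccccc3)C(C)(C)C)C2
F3 | step 10 | (5R,7S)-3-[(8Z,11Z)-heptadeca-8,11-dien-1-yl]-1-oxa-2-azaspiro[4.5]dec-2-en-7-ol | CCCCC/C=C\C/C=C\CCCCCCCC1=NO[C@@]2(C1)CCC[C@H](O)C2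
F0 | step 12 | none | none
F4 | step 14 | (5S)-3-[(8Z,11Z)-heptadeca-8,11-dien-1-yl]-1-oxa-2-azaspiro[4.5]deca-2,8-dien-7-ol (C7 epimers) | CCCCC/C=C\C/C=C\CCCCCCCC1=NO[C@]2(C1)CC=CC(O)C2
F5 | step 14 | (10Z,13Z)-1-[(1S)-1,5-dihydroxycyclohex-3-en-1-yl]nonadeca-10,13-dien-2-imine (C5 epimers) | CCCCC/C=C\C/C=C\CCCCCCCC(=N)C[C@@]1(O)CC=CC(O)C1
F6 | step 14 | (10Z,13Z)-1-[(1R)-1,5-dihydroxycyclohex-3-en-1-yl]nonadeca-10,13-dien-2-one (C5 epimers) | CCCCC/C=C\C/C=C\CCCCCCCC(=O)C[C@@]1(O)CC=CC(O)C1
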